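## Analysis of the target

The target 32 is a tetrahydrofuran (O1, C2–C5) whose C2 carries C5' of a 7'-methoxy-2',3'-dihydrobenzofuran (ring B), C3 a hydroxymethyl group, C4 a hydroxyl group and C5 a 4-hydroxy-3-methoxybenzyl group (ring C); the dihydrobenzofuran carries a 4-hydroxy-3-methoxyphenyl group (ring A) at C2' and a hydroxymethyl group at C3'. There are six stereocentres in two sets that cannot pass information to each other across ring B. On the tetrahydrofuran the C2 aryl, C4 hydroxyl and C5 benzyl groups lie on one face and the C3 hydroxymethyl group on the other (2,3-trans, 3,4-trans, 4,5-cis); on the dihydrobenzofuran the C2' aryl and C3' hydroxymethyl groups are cis. The cis-dihydrobenzofuran is the less stable isomer: with a free hydroxyl group para to C2' on ring A, the C2'–O1' bond can open to a quinone methide under acid or base and reclose trans, and both it and the benzylic C2–O1 bond are open to hydrogenolysis. Three oxygenated arenes that are nucleophiles towards cations and substrates for oxidants must be carried, together with two phenols and two primary alcohols. The difficulty is to set the 4,5-cis/3,4-trans pattern and the absolute configuration of each set independently, without disturbing the cis-dihydrobenzofuran. The strategy rests on the C4 oxygen: cis to the C5 and C2 substituents and trans to C3 is where the acyl group of a 3-acyltetrahydrofuran sits when the ring is made by cyclisation of an alkene onto an oxocarbenium ion followed by a ring-contracting 1,2-shift, and an acetyl group can be exchanged for oxygen with retention.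

## Retrosynthetic reasoning

**32 ⇒ 31 ⇒ 30.** The last two operations only unmask. The four acetates of 31 are exchanged for hydrogen, and before that the silyl ether of 30 is cleaved while both phenols are still esters. No skeletal bond is cut. The gain is an endgame without hydrogenolysis or strong acid, both of which threaten the benzylic C–O bonds at C2 and C2'.

**30 ⇒ 29.** The C4–O bond is traced back to the C4–acetyl bond of 29. A peracid oxidation with migration of the secondary ring carbon must insert oxygen with retention, so the configuration of C4 is decided one step earlier.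

**29 ⇒ 11 + 27 (through 28).** Three bonds are cut: C2–O1, C2–C3 and C4–C5. This divides the molecule into two halves of similar size, aldehyde 11 and diol 27, and makes C2, C3 and C4 follow from the single pre-set centre C5. The aldehyde cannot enolise. The forward reaction must form the acetal 28, open it to the oxocarbenium ion on O1, let the E-alkene attack C2 through C3, and shift C5 from the carbinol carbon to C4. Two protecting groups are chosen for this step alone:
- Ring C is an aryl acetate. A 3,4-dialkoxybenzyl group on C5 would close onto the oxocarbenium ion through its carbon para to the methoxy group faster than the alkene does.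
- The allylic oxygen carries a bulky silyl group that does not bind the Lewis acid, so the alkene is not deactivated further.

Ring A is an acetate as well, so that the C2'–O1' bond does not ionise.

**11 ⇒ 10 ⇒ 9 ⇒ 8.** The formyl group is masked as a dioxolane, and the acetoxymethyl group and the ring A acetate are traced to the ester 8. One hydride reduction converts the ester and frees the phenol; one acetylation covers both hydroxyl groups before any acid is used.

**8 ⇒ 7.** The C2'–C3' bond is cut. An aryl carbenoid at the future C3' inserts into the benzylic C–H bond of the ring A benzyl ether. This closes the five-membered ring, and a chiral dirhodium catalyst sets both stereocentres cis. It is placed early, on a small substrate.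

**7 ⇒ 5 + 6; 5 ⇒ 4 ⇒ 2 + 3; 2 ⇒ 1.** The aryl–carbon bond to the diazo ester comes from palladium-catalysed coupling of iodide 5 with 6, which gives the diazo compound directly. The benzyl ether comes from 2 and the acidic phenol 3 under neutral conditions that spare the aryl acetate. Compound 2 is the reduction product of 1.

**27 ⇒ 25 ⇒ 18 + 22.** Ring C is a silyl ether while organometallic reagents are used and is changed to the acetate at the end. The bond between the tertiary carbinol carbon and the alkene is cut: a chelation-controlled addition of the E-alkenyl metal from 22 to the hydroxy ketone 18. The tertiary centre is lost in the later 1,2-shift, so its control is a convenience; the (2S,3S) isomer is nonetheless the one that places the methyl group where it cannot migrate.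

**18 ⇒ 17 ⇒ 16 ⇒ 13 + 14; 13 ⇒ 12.** The methyl ketone comes from the N-methoxy-N-methylamide 17 and this from ester 16. The ArCH2–CH bond of 16 is cut: the aryl copper reagent from 13 opens the epoxide 14 at its CH2 group, so the C5 stereocentre is bought and never touched.

**22 ⇒ 20 ⇒ 19.** The E-vinyl iodide comes from syn hydrometalation and iodination of the alkyne 20, the silyl ether of 19.

## Alternatives that were turned down

**Alternative 1:** Only the C2–C3 bond of the tetrahydrofuran is cut. The precursor is the enol acetal A1, a 2-aryl-4-alkylidene-1,3-dioxolane whose acetal carbon is the future C2 and whose ester-bearing alkylidene carbon is the future C3.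
- Forward key step: an alkylaluminium chloride breaks the acetal C–O bond on the enol side, and the aluminium enolate returns to the oxocarbenium carbon through carbon (an oxygen-to-carbon shift of the Petasis–Ferrier type). This gives the 4-oxotetrahydrofuran-3-carboxylate A2 with the C2 and C5 substituents cis.
- For it: the nucleophile is an enolate, far more reactive than the alkene of 27. C2–C3 bond formation is safer than in step 17 and ring C cannot intervene. On this point the alternative is the stronger one.
- Against it: C4 arrives as a ketone. The hydroxyl group must then come from hydride addition on the face that carries the C3 substituent, with the C5 benzyl group on the other face, and neither face is clearly preferred. C3 of A2 is a β-keto ester carbon that sets itself only by equilibration. Making A1 needs a carbonyl olefination with an ester-bearing reagent, and A1 is acid-labile. The benzyl ether on ring A leaves C2'–O1' open to ionisation by the aluminium Lewis acid.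
- Comparison: the step count after the key step is similar. The alternative buys a safer bond formation at the price of an uncontrolled C4; the chosen route keeps the harder bond formation but lets every tetrahydrofuran stereocentre follow from C5.

**Alternative 2:** This addresses only the dihydrobenzofuran half. The O1'–C7a' bond is cut. The precursor is the secondary benzylic alcohol A3 with a triflate at C7a'; its two stereocentres would come from an anti-selective aldol reaction joining the ring B and ring A halves.
- Forward key step: a palladium catalyst with a bulky biaryl dialkylphosphine and a phosphate base couples the C2' hydroxyl group with C7a', giving the cis-dihydrobenzofuran A4 with the formyl group masked as a dioxolane.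
- For it: absolute and relative configuration come from an auxiliary-controlled aldol of known sense, and the ring closure touches neither stereocentre. This is stronger than relying on the facial preference of a chiral dirhodium catalyst, as step 5 does.
- Against it: the palladium alkoxide of a secondary benzylic alcohol has a β-hydrogen and readily gives the aryl ketone. The triflate carbon lies between a methoxy group and a branched side chain, so oxidative addition and C–O reductive elimination are slow. The aldolate can fragment by retro-aldol under base. The aldol, auxiliary removal, reduction, protection and triflation add about four steps to what steps 4 and 5 do in two.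
- Comparison: the tetrahydrofuran would still be made as in step 17. The chosen route offers the shorter entry to 11, and a shortfall in enantiomeric purity can be corrected by the resolution held in reserve or at the stage of 29.

**Alternative 3:** The same C–H insertion as in step 5, cutting C2'–C3', but placed after the tetrahydrofuran is complete. The aryldiazoacetate A5 carries the whole tetrahydrofuran on ring B and the ring A benzyl ether on the C7a' oxygen.
- Forward key step: a chiral dirhodium carboxylate decomposes A5, and insertion into the benzylic ether C–H bond gives the cis ester A6.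
- For it: the cis-dihydrobenzofuran never meets the Lewis acid of the Prins step or the peracid, a real advantage over the chosen route. The Prins partner would be a simple, robust aldehyde.
- Against it: the step with the least predictable selectivity moves to the end, onto the most valuable intermediate. A5 offers the carbenoid other activated C–H bonds (the benzylic ether C–H at C2 and four further benzyl ether methylene groups); the five-membered transition state favours the intended one, but by-products would be hard to remove so late. A shortfall in enantioselectivity appears as a diastereomer with remote stereocentres. The diazo group must be installed on a late aryl iodide, the ester must still be reduced, and four benzyl ethers must be removed by hydrogenolysis next to two benzylic ring C–O bonds.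
- Comparison: the chosen route performs the insertion on a small substrate at the start and joins two halves of similar size late. The inverted order is kept as the reserve plan for step 17.

Key step: step 17

Assumption: Rh2(S-PTTL)4 is taken to deliver the (2R,3S)-cis ester 8; should its sense be the opposite, the enantiomeric catalyst Rh2(R-PTTL)4 is used and nothing else changes.

## Route

Tetrahydrofuran atoms are numbered O1, C2 (aryl), C3, C4, C5 (benzyl) as in the target throughout. Ar(B) stands for the (2R,3R)-2-(4-acetoxy-3-methoxyphenyl)-3-(acetoxymethyl)-7-methoxy-2,3-dihydrobenzofuran-5-yl group of 11.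

Step 1
Reactants: 1 4-formyl-2-methoxyphenyl acetate (vanillin acetate)
Product: 2 4-(hydroxymethyl)-2-methoxyphenyl acetate
Conditions: NaBH4, THF–H2O (10:1), 0 °C, short reaction time; aq. NH4Cl
Reagents that add atoms: none
Why: Borohydride reduction of an aryl aldehyde; the aryl acetate is not reduced by NaBH4 at 0 °C in the time needed, and the nearly neutral medium avoids acetyl loss.

Step 2
Reactants: 2 4-(hydroxymethyl)-2-methoxyphenyl acetate; 3 4-hydroxy-3-iodo-5-methoxybenzaldehyde (5-iodovanillin)
Product: 4 4-[(4-formyl-2-iodo-6-methoxyphenoxy)methyl]-2-methoxyphenyl acetate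
Conditions: PPh3, DIAD, THF, 0 °C → rt
Reagents that add atoms: none
Why: Mitsunobu etherification of a primary benzylic alcohol with an acidic phenol (flanked by iodine, para to formyl); the neutral conditions keep the aryl acetate, which a carbonate-mediated alkylation could transfer or cleave.

Step 3
Reactants: 4 4-[(4-formyl-2-iodo-6-methoxyphenoxy)methyl]-2-methoxyphenyl acetate
Product: 5 4-{[4-(1,3-dioxolan-2-yl)-2-iodo-6-methoxyphenoxy]methyl}-2-methoxyphenyl acetate
Conditions: Me3SiOCH2CH2OSiMe3, Me3SiOTf (2 mol%), CH2Cl2, −78 → −20 °C; pyridine quench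
Reagents that add atoms: 1,2-bis(trimethylsilyloxy)ethane, C[Si](C)(C)OCCO[Si](C)(C)C
Why: Aprotic silyl-transfer acetalisation driven by formation of hexamethyldisiloxane; it masks the aldehyde against the diazo ester, the carbenoid and LiAlH4 without exposing the aryl acetate to an alcohol and acid.

Step 4
Reactants: 5 4-{[4-(1,3-dioxolan-2-yl)-2-iodo-6-methoxyphenoxy]methyl}-2-methoxyphenyl acetate; 6 ethyl diazoacetate
Product: 7 ethyl 2-{2-[(4-acetoxy-3-methoxybenzyl)oxy]-5-(1,3-dioxolan-2-yl)-3-methoxyphenyl}-2-diazoacetate
Conditions: Pd(PPh3)4 (5 mol%), Ag2CO3 (0.5 equiv), Et3N, toluene, rt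
Reagents that add atoms: none
Why: Palladium-catalysed cross-coupling of an aryl iodide with the C–H bond of ethyl diazoacetate: oxidative addition to zerovalent palladium, base-assisted palladation of the diazo carbon and reductive elimination at room temperature, with the diazo group retained.

Step 5
Reactants: 7 ethyl 2-{2-[(4-acetoxy-3-methoxybenzyl)oxy]-5-(1,3-dioxolan-2-yl)-3-methoxyphenyl}-2-diazoacetate
Product: 8 ethyl (2R,3S)-2-(4-acetoxy-3-methoxyphenyl)-5-(1,3-dioxolan-2-yl)-7-methoxy-2,3-dihydrobenzofuran-3-carboxylate (2,3-cis)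
Conditions: Rh2(S-PTTL)4, dirhodium tetrakis[N-phthaloyl-(S)-tert-leucinate] (1 mol%), toluene, −60 °C
Reagents that add atoms: none
Why: Intramolecular 1,5 C–H insertion of a donor/acceptor rhodium carbenoid into the benzylic ether C–H bond closes the dihydrobenzofuran. The chiral carboxylate ligands set C2 and C3 (cis, catalyst control), and the kinetic cis ester is not epimerised at this temperature.

Step 6
Reactants: 8 ethyl (2R,3S)-2-(4-acetoxy-3-methoxyphenyl)-5-(1,3-dioxolan-2-yl)-7-methoxy-2,3-dihydrobenzofuran-3-carboxylate
Product: 9 4-[(2R,3R)-5-(1,3-dioxolan-2-yl)-3-(hydroxymethyl)-7-methoxy-2,3-dihydrobenzofuran-2-yl]-2-methoxyphenol (2,3-cis)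
Conditions: LiAlH4, THF, −20 → 0 °C; aq. potassium sodium tartrate
Reagents that add atoms: none
Why: Hydride reduction converts the ester into the hydroxymethyl group and cleaves the aryl acetate in the same operation. Hydride addition is faster than enolisation, so C3 keeps its configuration, and the dioxolane is inert.

Step 7
Reactants: 9 4-[(2R,3R)-5-(1,3-dioxolan-2-yl)-3-(hydroxymethyl)-7-methoxy-2,3-dihydrobenzofuran-2-yl]-2-methoxyphenol
Product: 10 [(2R,3R)-2-(4-acetoxy-3-methoxyphenyl)-5-(1,3-dioxolan-2-yl)-7-methoxy-2,3-dihydrobenzofuran-3-yl]methyl acetate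
Conditions: Ac2O, pyridine, DMAP (cat.), CH2Cl2, 0 °C → rt
Reagents that add atoms: acetic anhydride, CC(=O)OC(C)=O
Why: Acylation of the phenol and the primary alcohol; the electron-withdrawing ester is back on ring A before any acid is applied.

Step 8
Reactants: 10 [(2R,3R)-2-(4-acetoxy-3-methoxyphenyl)-5-(1,3-dioxolan-2-yl)-7-methoxy-2,3-dihydrobenzofuran-3-yl]methyl acetate
Product: 11 [(2R,3R)-2-(4-acetoxy-3-methoxyphenyl)-5-formyl-7-methoxy-2,3-dihydrobenzofuran-3-yl]methyl acetate
Conditions: pyridinium p-toluenesulfonate (cat.), acetone–H2O (10:1), 45 °C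
Reagents that add atoms: water, O
Why: Mild acid hydrolysis of an electron-rich aryl dioxolane; both acetates survive, and the acetate on ring A keeps the C2–O bond of the dihydrobenzofuran from ionising.

Step 9
Reactants: 12 4-bromo-2-methoxyphenol
Product: 13 (4-bromo-2-methoxyphenoxy)(tert-butyl)dimethylsilane
Conditions: t-BuMe2SiCl, imidazole, DMF, rt
Reagents that add atoms: tert-butyldimethylsilyl chloride, CC(C)(C)[Si](C)(C)Cl
Why: Silylation of a phenol; the silyl ether tolerates Grignard formation and the organomagnesium steps that an aryl acetate would not.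

Step 10
Reactants: 13 (4-bromo-2-methoxyphenoxy)(tert-butyl)dimethylsilane; 14 methyl (S)-oxirane-2-carboxylate (methyl (S)-glycidate)
Product: 16 methyl (S)-3-{4-[(tert-butyldimethylsilyl)oxy]-3-methoxyphenyl}-2-hydroxypropanoate, via arylmagnesium bromide 15 (not isolated)
Conditions: Mg turnings, THF, 40 °C; then CuI (10 mol%) and 14, THF, −40 → −20 °C; aq. NH4Cl
Reagents that add atoms: none
Why: Copper-catalysed SN2 opening of the terminal epoxide at its CH2 group by the aryl Grignard reagent, faster than carbonyl addition at this temperature. The stereocentre of 14 is not involved and becomes C5 of the target.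

Step 11
Reactants: 16 methyl (S)-3-{4-[(tert-butyldimethylsilyl)oxy]-3-methoxyphenyl}-2-hydroxypropanoate
Product: 17 (S)-3-{4-[(tert-butyldimethylsilyl)oxy]-3-methoxyphenyl}-2-hydroxy-N-methoxy-N-methylpropanamide
Conditions: MeNH(OMe)·HCl, i-PrMgCl, THF, −20 → 0 °C
Reagents that add atoms: N,O-dimethylhydroxylamine hydrochloride, CNOC.Cl
Why: Aminolysis of the ester by the magnesium amide of N,O-dimethylhydroxylamine (Weinreb amide formation); the free hydroxyl group is carried as its alkoxide, which also guards the α-centre against enolisation.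

Step 12
Reactants: 17 (S)-3-{4-[(tert-butyldimethylsilyl)oxy]-3-methoxyphenyl}-2-hydroxy-N-methoxy-N-methylpropanamide
Product: 18 (S)-4-{4-[(tert-butyldimethylsilyl)oxy]-3-methoxyphenyl}-3-hydroxybutan-2-one
Conditions: MeMgBr (3 equiv), THF, −20 → 0 °C; aq. NH4Cl
Reagents that add atoms: methylmagnesium bromide, C[Mg]Br
Why: Weinreb ketone synthesis; the chelated tetrahedral intermediate prevents a second addition, and the magnesium alkoxide at the α-oxygen suppresses enolisation towards the stereocentre.

Step 13
Reactants: 19 prop-2-yn-1-ol (propargyl alcohol)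
Product: 20 tert-butyldiphenyl(prop-2-yn-1-yloxy)silane
Conditions: t-BuPh2SiCl, imidazole, CH2Cl2, 0 °C → rt
Reagents that add atoms: tert-butyldiphenylsilyl chloride, CC(C)(C)[Si](Cl)(c1ccccc1)c1ccccc1
Why: Silylation of a primary alcohol; the robust, poorly coordinating silyl ether survives t-BuLi, SnCl4 and peracid and does not bind the Lewis acid of step 17.

Step 14
Reactants: 20 tert-butyldiphenyl(prop-2-yn-1-yloxy)silane
Product: 22 (E)-tert-butyl[(3-iodoprop-2-en-1-yl)oxy]diphenylsilane, via alkenylzirconocene chloride 21 (not isolated)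
Conditions: Cp2Zr(H)Cl, THF, rt; then I2, 0 °C
Reagents that add atoms: iodine, II
Why: Hydrozirconation adds Zr–H syn across the terminal alkyne with zirconium at the terminal carbon, and iodinolysis proceeds with retention, giving the E-vinyl iodide only.

Step 15
Reactants: 22 (E)-tert-butyl[(3-iodoprop-2-en-1-yl)oxy]diphenylsilane; 18 (S)-4-{4-[(tert-butyldimethylsilyl)oxy]-3-methoxyphenyl}-3-hydroxybutan-2-one
Product: 25 (2S,3S,4E)-6-[(tert-butyldiphenylsilyl)oxy]-1-{4-[(tert-butyldimethylsilyl)oxy]-3-methoxyphenyl}-3-methylhex-4-ene-2,3-diol, via alkenyllithium 23 (not isolated), via alkenylmagnesium bromide 24 (not isolated)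
Conditions: 22 (2.6 equiv), t-BuLi (5.2 equiv), Et2O, −78 °C; MgBr2·OEt2, −78 → −40 °C; then 18, THF, −78 → −40 °C; aq. NH4Cl
Reagents that add atoms: none
Why: Iodine–lithium exchange and transmetalation to magnesium keep the E geometry. The first equivalent deprotonates the hydroxyl group, the magnesium alkoxide chelates the ketone in a five-membered ring, and the second equivalent adds on the face away from the arylmethyl group (chelation-controlled 1,2-addition), setting the tertiary carbinol as S. This centre is erased in step 17, so a minor epimer would not change the outcome.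

Step 16
Reactants: 25 (2S,3S,4E)-6-[(tert-butyldiphenylsilyl)oxy]-1-{4-[(tert-butyldimethylsilyl)oxy]-3-methoxyphenyl}-3-methylhex-4-ene-2,3-diol
Product: 27 4-{(2S,3S,4E)-6-[(tert-butyldiphenylsilyl)oxy]-2,3-dihydroxy-3-methylhex-4-en-1-yl}-2-methoxyphenyl acetate, via phenol 26 (not isolated)
Conditions: Bu4NF (1.05 equiv), THF, −20 °C; then Ac2O (1.2 equiv), −20 → 0 °C
Reagents that add atoms: acetic anhydride, CC(=O)OC(C)=O
Why: Fluoride cleaves the aryl silyl ether far faster than the primary alkyl tert-butyldiphenylsilyl ether, and the phenoxide set free is acetylated much faster than the secondary and tertiary hydroxyl groups (desilylation–acylation in one flask).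

Step 17
Reactants: 11 [(2R,3R)-2-(4-acetoxy-3-methoxyphenyl)-5-formyl-7-methoxy-2,3-dihydrobenzofuran-3-yl]methyl acetate; 27 4-{(2S,3S,4E)-6-[(tert-butyldiphenylsilyl)oxy]-2,3-dihydroxy-3-methylhex-4-en-1-yl}-2-methoxyphenyl acetate
Product: 29 acetyl tetrahydrofuran (C2: Ar(B); C3: CH2OSi-t-BuPh2; C4: acetyl; C5: 4-acetoxy-3-methoxybenzyl; the C2/C4/C5 substituents on one face and the C3 substituent on the other), via dioxolane acetal 28 (not isolated)
Conditions: pyridinium p-toluenesulfonate (10 mol%), benzene, reflux, Dean–Stark trap; evaporation; then SnCl4 (3 equiv), CH2Cl2, −78 → −25 °C; aq. NaHCO3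
Reagents that add atoms: none
Why: Acid-catalysed condensation of 11 with the secondary and tertiary hydroxyl groups of 27 gives the 2-aryl-4-alkenyl-1,3-dioxolane 28 (forming C2–O1; either acetal epimer serves), and SnCl4 then ionises the acetal bond to the tertiary oxygen, leaving an E-configured oxocarbenium ion on O1 and a tin alkoxide on the carbinol carbon. The alkene attacks C2 through C3 in a 6-endo Prins closure via a chair in which the ring B aryl group, the silyloxymethyl group and the ring C benzyl group are equatorial and the tin alkoxide is axial; the C4 cation is captured at once by 1,2-shift of C5 from the carbinol carbon, and this pinacol ring contraction closes the tetrahydrofuran through the C4–C5 bond and turns the carbinol carbon into the acetyl group. The closest known reaction type is the Prins cyclisation–pinacol rearrangement of acetals of allylic 1,2-diols to 3-acyltetrahydrofurans, known for aromatic aldehydes and for E-1,2-disubstituted alkenes. C2 is set by the equatorial aryl group of the E-oxocarbenium ion (cis to the C5 substituent), C3 by the E geometry of the alkene (trans to the C2 aryl group) and C4 by the suprafacial shift of C5 across the chair, which leaves the acetyl group cis to the C5 benzyl group; all three refer to the C5 centre that stems from 14, so the absolute sense does not depend on the dihydrobenzofuran. The alkene must win over ring C, whose carbon para to the methoxy group could otherwise close onto the same oxocarbenium ion (oxa-Pictet–Spengler reaction): ring C is therefore an aryl acetate, made poorer still by SnCl4 binding, and the allylic oxygen carries a bulky silyl group that does not bind the Lewis acid. The C2'–O1' bond must stay closed, which the acetate on ring A secures, and the right group must migrate: in the chair from the (2S,3S)-diol the methyl group is equatorial and lies in the nodal plane of the empty orbital at C4, so only the ring bond to C5 is placed to shift, and the tertiary alkoxide makes the shift irreversible.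

Step 18
Reactants: 29 acetyl tetrahydrofuran (C2: Ar(B); C3: CH2OSi-t-BuPh2; C4: acetyl; C5: 4-acetoxy-3-methoxybenzyl)
Product: 30 C4 acetate (C2: Ar(B); C3: CH2OSi-t-BuPh2; C4: acetoxy on the face of the C2 and C5 substituents; C5: 4-acetoxy-3-methoxybenzyl)
Conditions: mCPBA (3 equiv), NaHCO3, CH2Cl2, 0 °C → rt, dark
Reagents that add atoms: 3-chloroperbenzoic acid, O=C(OO)c1cccc(Cl)c1
Why: Baeyer–Villiger oxidation; the secondary ring carbon C4 migrates in preference to methyl and with retention, so the acetoxy group takes the place of the acetyl group. The buffer protects the benzylic ethers, and the aryl acetates on rings A and C damp arene oxidation.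

Step 19
Reactants: 30 C4 acetate (C2: Ar(B); C3: CH2OSi-t-BuPh2; C4: acetoxy; C5: 4-acetoxy-3-methoxybenzyl)
Product: 31 primary alcohol tetraacetate (C2: Ar(B); C3: CH2OH; C4: acetoxy; C5: 4-acetoxy-3-methoxybenzyl)
Conditions: HF·pyridine, pyridine, THF, 0 °C → rt
Reagents that add atoms: none
Why: Fluoride-mediated cleavage of the primary silyl ether under buffered conditions, done while both phenols are still acetates so that no quinone methide-forming phenol is exposed to the acid.

Step 20
Reactants: 31 primary alcohol tetraacetate (C2: Ar(B); C3: CH2OH; C4: acetoxy; C5: 4-acetoxy-3-methoxybenzyl)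
Product: 32 target, (2S,3S,4S,5S)-tetrahydrofuran with 2-[(2R,3R)-2-(4-hydroxy-3-methoxyphenyl)-3-(hydroxymethyl)-7-methoxy-2,3-dihydrobenzofuran-5-yl], 3-hydroxymethyl, 4-hydroxy and 5-(4-hydroxy-3-methoxybenzyl) groups
Conditions: K2CO3 (0.3 equiv), MeOH, 0 → 10 °C; solid NH4Cl, filtration
Reagents that add atoms: none
Why: Carbonate-catalysed transesterification removes the two aryl and two alkyl acetates; low temperature, short exposure and a neutral quench keep the ring A phenoxide from opening the C2'–O1' bond.

## Compound list

1 | 4-formyl-2-methoxyphenyl acetate (vanillin acetate) | CC(=O)Oc1ccc(C=O)cc1OC | starting material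
2 | 4-(hydroxymethyl)-2-methoxyphenyl acetate | CC(=O)Oc1ccc(CO)cc1OC | intermediate
3 | 4-hydroxy-3-iodo-5-methoxybenzaldehyde (5-iodovanillin) | COc1cc(C=O)cc(I)c1O | starting material
4 | 4-[(4-formyl-2-iodo-6-methoxyphenoxy)methyl]-2-methoxyphenyl acetate | COc1cc(C=O)cc(I)c1OCc1ccc(OC(C)=O)c(OC)c1 | intermediate
5 | 4-{[4-(1,3-dioxolan-2-yl)-2-iodo-6-methoxyphenoxy]methyl}-2-methoxyphenyl acetate | COc1cc(C2OCCO2)cc(I)c1OCc1ccc(OC(C)=O)c(OC)c1 | intermediate
6 | ethyl diazoacetate | CCOC(=O)C=[N+]=[N-] | starting material
7 | ethyl 2-{2-[(4-acetoxy-3-methoxybenzyl)oxy]-5-(1,3-dioxolan-2-yl)-3-methoxyphenyl}-2-diazoacetate | CCOC(=O)C(=[N+]=[N-])c1cc(C2OCCO2)cc(OC)c1OCc1ccc(OC(C)=O)c(OC)c1 | intermediate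
8 | ethyl (2R,3S)-2-(4-acetoxy-3-methoxyphenyl)-5-(1,3-dioxolan-2-yl)-7-methoxy-2,3-dihydrobenzofuran-3-carboxylate (cis) | C1COC(O1)c1cc(OC)c2c(c1)[C@H](C(=O)OCC)[C@H](c1ccc(OC(C)=O)c(OC)c1)O2 | intermediate
9 | 4-[(2R,3R)-5-(1,3-dioxolan-2-yl)-3-(hydroxymethyl)-7-methoxy-2,3-dihydrobenzofuran-2-yl]-2-methoxyphenol (cis) | C1COC(O1)c1cc(OC)c2c(c1)[C@H](CO)[C@H](c1ccc(O)c(OC)c1)O2 | intermediate
10 | [(2R,3R)-2-(4-acetoxy-3-methoxyphenyl)-5-(1,3-dioxolan-2-yl)-7-methoxy-2,3-dihydrobenzofuran-3-yl]methyl acetate | C1COC(O1)c1cc(OC)c2c(c1)[C@H](COC(C)=O)[C@H](c1ccc(OC(C)=O)c(OC)c1)O2 | intermediate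
11 | [(2R,3R)-2-(4-acetoxy-3-methoxyphenyl)-5-formyl-7-methoxy-2,3-dihydrobenzofuran-3-yl]methyl acetate | O=Cc1cc(OC)c2c(c1)[C@H](COC(C)=O)[C@H](c1ccc(OC(C)=O)c(OC)c1)O2 | intermediate
12 | 4-bromo-2-methoxyphenol | COc1cc(Br)ccc1O | starting material
13 | (4-bromo-2-methoxyphenoxy)(tert-butyl)dimethylsilane | COc1cc(Br)ccc1O[Si](C)(C)C(C)(C)C | intermediate
14 | methyl (S)-oxirane-2-carboxylate | COC(=O)[C@@H]1CO1 | starting material
15 | {4-[(tert-butyldimethylsilyl)oxy]-3-methoxyphenyl}magnesium bromide | COc1cc([Mg]Br)ccc1O[Si](C)(C)C(C)(C)C | intermediate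
16 | methyl (S)-3-{4-[(tert-butyldimethylsilyl)oxy]-3-methoxyphenyl}-2-hydroxypropanoate | COC(=O)[C@@H](O)Cc1ccc(O[Si](C)(C)C(C)(C)C)c(OC)c1 | intermediate
17 | (S)-3-{4-[(tert-butyldimethylsilyl)oxy]-3-methoxyphenyl}-2-hydroxy-N-methoxy-N-methylpropanamide | CON(C)C(=O)[C@@H](O)Cc1ccc(O[Si](C)(C)C(C)(C)C)c(OC)c1 | intermediate
18 | (S)-4-{4-[(tert-butyldimethylsilyl)oxy]-3-methoxyphenyl}-3-hydroxybutan-2-one | CC(=O)[C@@H](O)Cc1ccc(O[Si](C)(C)C(C)(C)C)c(OC)c1 | intermediate
19 | prop-2-yn-1-ol | C#CCO | starting material
20 | tert-butyldiphenyl(prop-2-yn-1-yloxy)silane | C#CCO[Si](c1ccccc1)(c1ccccc1)C(C)(C)C | intermediate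
21 | (E)-{3-[(tert-butyldiphenylsilyl)oxy]prop-1-enyl}zirconocene chloride, Cp2Zr(Cl)(alkenyl) | Cl[Zr](/C=C/CO[Si](c1ccccc1)(c1ccccc1)C(C)(C)C)(C1C=CC=C1)C1C=CC=C1 | intermediate
22 | (E)-tert-butyl[(3-iodoprop-2-en-1-yl)oxy]diphenylsilane | I/C=C/CO[Si](c1ccccc1)(c1ccccc1)C(C)(C)C | intermediate
23 | (E)-3-[(tert-butyldiphenylsilyl)oxy]prop-1-enyllithium | [Li]/C=C/CO[Si](c1ccccc1)(c1ccccc1)C(C)(C)C | intermediate
24 | (E)-3-[(tert-butyldiphenylsilyl)oxy]prop-1-enylmagnesium bromide | Br[Mg]/C=C/CO[Si](c1ccccc1)(c1ccccc1)C(C)(C)C | intermediate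
25 | (2S,3S,4E)-6-[(tert-butyldiphenylsilyl)oxy]-1-{4-[(tert-butyldimethylsilyl)oxy]-3-methoxyphenyl}-3-methylhex-4-ene-2,3-diol | COc1cc(C[C@H](O)[C@@](C)(O)/C=C/CO[Si](c2ccccc2)(c2ccccc2)C(C)(C)C)ccc1O[Si](C)(C)C(C)(C)C | intermediate
26 | 4-{(2S,3S,4E)-6-[(tert-butyldiphenylsilyl)oxy]-2,3-dihydroxy-3-methylhex-4-en-1-yl}-2-methoxyphenol | COc1cc(C[C@H](O)[C@@](C)(O)/C=C/CO[Si](c2ccccc2)(c2ccccc2)C(C)(C)C)ccc1O | intermediate
27 | 4-{(2S,3S,4E)-6-[(tert-butyldiphenylsilyl)oxy]-2,3-dihydroxy-3-methylhex-4-en-1-yl}-2-methoxyphenyl acetate | COc1cc(C[C@H](O)[C@@](C)(O)/C=C/CO[Si](c2ccccc2)(c2ccccc2)C(C)(C)C)ccc1OC(C)=O | intermediate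
28 | 1,3-dioxolane acetal of 11 and 27 (acetal carbon: Ar(B); ring C4: 4-acetoxy-3-methoxybenzyl; ring C5: methyl and (E)-3-silyloxyprop-1-enyl; both epimers at the acetal carbon) | COc1cc(C[C@@H]2OC(c3cc(OC)c4c(c3)[C@H](COC(C)=O)[C@H](c3ccc(OC(C)=O)c(OC)c3)O4)O[C@@]2(C)/C=C/CO[Si](c2ccccc2)(c2ccccc2)C(C)(C)C)ccc1OC(C)=O | intermediate
29 | acetyl tetrahydrofuran (C2: Ar(B); C3: CH2OSi-t-BuPh2; C4: acetyl; C5: 4-acetoxy-3-methoxybenzyl; C2/C4/C5 substituents cis, C3 trans) | COc1cc(C[C@@H]2O[C@H](c3cc(OC)c4c(c3)[C@H](COC(C)=O)[C@H](c3ccc(OC(C)=O)c(OC)c3)O4)[C@@H](CO[Si](c3ccccc3)(c3ccccc3)C(C)(C)C)[C@@H]2C(C)=O)ccc1OC(C)=O | intermediate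
30 | C4 acetate (as 29 with acetoxy in place of acetyl at C4, same configuration) | COc1cc(C[C@@H]2O[C@H](c3cc(OC)c4c(c3)[C@H](COC(C)=O)[C@H](c3ccc(OC(C)=O)c(OC)c3)O4)[C@@H](CO[Si](c3ccccc3)(c3ccccc3)C(C)(C)C)[C@@H]2OC(C)=O)ccc1OC(C)=O | intermediate
31 | primary alcohol tetraacetate (as 30 with CH2OH at C3) | COc1cc(C[C@@H]2O[C@H](c3cc(OC)c4c(c3)[C@H](COC(C)=O)[C@H](c3ccc(OC(C)=O)c(OC)c3)O4)[C@@H](CO)[C@@H]2OC(C)=O)ccc1OC(C)=O | intermediate
32 | (2S,3S,4S,5S)-5-(4-hydroxy-3-methoxybenzyl)-2-[(2R,3R)-2-(4-hydroxy-3-methoxyphenyl)-3-(hydroxymethyl)-7-methoxy-2,3-dihydrobenzofuran-5-yl]-3-(hydroxymethyl)tetrahydrofuran-4-ol (target numbering) | COc1cc(C[C@@H]2O[C@H](c3cc(OC)c4c(c3)[C@H](CO)[C@H](c3ccc(O)c(OC)c3)O4)[C@@H](CO)[C@@H]2O)ccc1O | target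

## Step count and risks

Total: 20 steps. Longest linear sequence: 12 steps (1 → 2 → 4 → 5 → 7 → 8 → 9 → 10 → 11 → 29 → 30 → 31 → 32). The diol branch from 12 contributes 6 steps and the vinyl iodide branch from 19 contributes 2.

**Step 17 (key step).** The most likely failure is slow capture of the oxocarbenium ion. It is stabilised by the ring oxygen para to it on ring B, and the alkene is deactivated by two allylic C–O bonds. Ionisation of the tertiary allylic C–O bond, or closure onto ring C despite its acetate, may then take over.

The fallback inverts the order of ring construction, so that the oxocarbenium ion is less stabilised and the dihydrobenzofuran is built afterwards. It sets out from 3 and 27 and returns at 32.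
- 3 is acylated with 2,2,2-trichloroethyl chloroformate and pyridine to the aryl carbonate F1.
- F1 and 27 are condensed and rearranged as in step 17, through the acetal F2, to the acetyl tetrahydrofuran F3.
- Baeyer–Villiger oxidation as in step 18 gives the acetate F4.
- Zn in AcOH–THF removes the carbonate to give the iodophenol F5.
- Mitsunobu etherification with 2 as in step 2 gives the benzyl ether F6.
- Coupling with 6 as in step 4 gives the aryldiazoacetate F7.
- Insertion with Rh2(S-PTTL)4 as in step 5 gives the cis ester F8.
- LiAlH4 reduces the ester and the three acetates to the silyl ether F9.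
- Bu4NF buffered with AcOH gives 32.

**Step 5.** The risk is insufficient enantioselectivity or cis-selectivity. The substrate differs from the simplest cases by its ethyl ester, its second ortho substituent and the acetal. A shortfall would surface as a diastereomer of 29.

The fallback replaces catalyst control by resolution; it sets out from scalemic 9 and returns to enantiopure 9. Both hydroxyl groups of 9 are esterified with (S)-2-methoxy-2-phenylacetic acid (EDC, DMAP) to the bis-ester F10. Its diastereomers are separated by crystallisation or chromatography, and LiAlH4 returns 9.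

**Step 4.** The risk is loss of the diazo ester by dimerisation and protodeiodination of the hindered, electron-rich iodide before coupling.

The fallback separates carbon–carbon bond formation from diazo installation; it sets out from 5 and returns at 7. Palladium-catalysed coupling of 5 with the Reformatsky reagent BrZnCH2CO2Et (Pd(dba)2 with a bulky dialkylphosphine, THF, rt) gives the arylacetate F11. Regitz diazo transfer (4-acetamidobenzenesulfonyl azide, DBU, MeCN, 0 °C) then gives 7.

**Step 18.** The risk is that migration of the β-oxygenated secondary carbon is slow, so that peracid oxidation of the electron-rich ring B or epimerisation at C4 competes.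

The fallback exchanges the acetyl group for acetate without a peracid; it sets out from 29 and returns at 30. Takai–Lombardo methylenation (Zn, CH2Br2, TiCl4, which spares the acetates) gives the isopropenyl compound F12. Ozonolysis in CH2Cl2–MeOH at −78 °C, with an indicator to protect the arenes, followed by Ac2O, Et3N and DMAP, triggers a Criegee rearrangement of the methoxy hydroperoxide, with C4 migrating with retention, to give 30.

**Step 20.** The risk is epimerisation at C2' by quinone methide opening once ring A is a phenoxide in methanol.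

The fallback removes the acetates by hydride reduction instead of base-mediated solvolysis; it sets out from 31 and returns at 32. LiAlH4 in THF at −20 °C with aq. potassium sodium tartrate work-up is used, so that no free phenoxide stands in a protic medium; no new compound is made.

## Further compounds

F1 | step 17 | 4-formyl-2-iodo-6-methoxyphenyl 2,2,2-trichloroethyl carbonate | O=Cc1cc(I)c(OC(=O)OCC(Cl)(Cl)Cl)c(OC)c1
F2 | step 17 | 1,3-dioxolane acetal of F1 and 27 (both epimers at the acetal carbon) | COc1cc(C[C@@H]2OC(c3cc(I)c(OC(=O)OCC(Cl)(Cl)Cl)c(OC)c3)O[C@@]2(C)/C=C/CO[Si](c2ccccc2)(c2ccccc2)C(C)(C)C)ccc1OC(C)=O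
F3 | step 17 | acetyl tetrahydrofuran with 3-iodo-5-methoxy-4-(trichloroethoxycarbonyloxy)phenyl at C2 | COc1cc(C[C@@H]2O[C@H](c3cc(I)c(OC(=O)OCC(Cl)(Cl)Cl)c(OC)c3)[C@@H](CO[Si](c3ccccc3)(c3ccccc3)C(C)(C)C)[C@@H]2C(C)=O)ccc1OC(C)=O
F4 | step 17 | C4 acetate of F3 | COc1cc(C[C@@H]2O[C@H](c3cc(I)c(OC(=O)OCC(Cl)(Cl)Cl)c(OC)c3)[C@@H](CO[Si](c3ccccc3)(c3ccccc3)C(C)(C)C)[C@@H]2OC(C)=O)ccc1OC(C)=O
F5 | step 17 | iodophenol (4-hydroxy-3-iodo-5-methoxyphenyl at C2) | COc1cc(C[C@@H]2O[C@H](c3cc(I)c(O)c(OC)c3)[C@@H](CO[Si](c3ccccc3)(c3ccccc3)C(C)(C)C)[C@@H]2OC(C)=O)ccc1OC(C)=O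
F6 | step 17 | 4-acetoxy-3-methoxybenzyl ether of F5 | COc1cc(C[C@@H]2O[C@H](c3cc(I)c(OCc4ccc(OC(C)=O)c(OC)c4)c(OC)c3)[C@@H](CO[Si](c3ccccc3)(c3ccccc3)C(C)(C)C)[C@@H]2OC(C)=O)ccc1OC(C)=O
F7 | step 17 | aryldiazoacetate from F6 | COc1cc(C[C@@H]2O[C@H](c3cc(C(=[N+]=[N-])C(=O)OCC)c(OCc4ccc(OC(C)=O)c(OC)c4)c(OC)c3)[C@@H](CO[Si](c3ccccc3)(c3ccccc3)C(C)(C)C)[C@@H]2OC(C)=O)ccc1OC(C)=O
F8 | step 17 | cis-dihydrobenzofuran-3-carboxylate on the complete tetrahydrofuran | COc1cc(C[C@@H]2O[C@H](c3cc(OC)c4c(c3)[C@H](C(=O)OCC)[C@H](c3ccc(OC(C)=O)c(OC)c3)O4)[C@@H](CO[Si](c3ccccc3)(c3ccccc3)C(C)(C)C)[C@@H]2OC(C)=O)ccc1OC(C)=O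
F9 | step 17 | tert-butyldiphenylsilyl ether of 32 at the C3 hydroxymethyl group | COc1cc(C[C@@H]2O[C@H](c3cc(OC)c4c(c3)[C@H](CO)[C@H](c3ccc(O)c(OC)c3)O4)[C@@H](CO[Si](c3ccccc3)(c3ccccc3)C(C)(C)C)[C@@H]2O)ccc1O
F10 | step 5 | bis[(S)-2-methoxy-2-phenylacetate] of 9 | C1COC(O1)c1cc(OC)c2c(c1)[C@H](COC(=O)[C@@H](OC)c1ccccc1)[C@H](c1ccc(OC(=O)[C@@H](OC)c3ccccc3)c(OC)c1)O2
F11 | step 4 | ethyl 2-{2-[(4-acetoxy-3-methoxybenzyl)oxy]-5-(1,3-dioxolan-2-yl)-3-methoxyphenyl}acetate | CCOC(=O)Cc1cc(C2OCCO2)cc(OC)c1OCc1ccc(OC(C)=O)c(OC)c1
F12 | step 18 | isopropenyl tetrahydrofuran (as 29 with prop-1-en-2-yl at C4) | COc1cc(C[C@@H]2O[C@H](c3cc(OC)c4c(c3)[C@H](COC(C)=O)[C@H](c3ccc(OC(C)=O)c(OC)c3)O4)[C@@H](CO[Si](c3ccccc3)(c3ccccc3)C(C)(C)C)[C@@H]2C(C)=C)ccc1OC(C)=O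
F0 | step 20 | none | none
A1 | alternative 1 | 2-aryl-4-(methoxycarbonylmethylidene)-5-(4-benzyloxy-3-methoxybenzyl)-1,3-dioxolane | COC(=O)C=C1OC(c2cc(OC)c3c(c2)[C@H](COCc2ccccc2)[C@H](c2ccc(OCc4ccccc4)c(OC)c2)O3)O[C@H]1Cc1ccc(OCc2ccccc2)c(OC)c1
A2 | alternative 1 | 2,5-cis 4-oxotetrahydrofuran-3-carboxylate | COc1cc(C[C@@H]2O[C@H](c3cc(OC)c4c(c3)[C@H](COCc3ccccc3)[C@H](c3ccc(OCc5ccccc5)c(OC)c3)O4)[C@@H](C(=O)OC)C2=O)ccc1OCc1ccccc1
A3 | alternative 2 | aryl triflate with secondary benzylic alcohol | C1COC(O1)c1cc(OC)c(OS(=O)(=O)C(F)(F)F)c(c1)[C@H](COCc1ccccc1)[C@@H](O)c1ccc(OCc2ccccc2)c(OC)c1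
A4 | alternative 2 | cis-dihydrobenzofuran with dioxolane-masked 5-formyl group | C1COC(O1)c1cc(OC)c2c(c1)[C@H](COCc1ccccc1)[C@H](c1ccc(OCc3ccccc3)c(OC)c1)O2
A5 | alternative 3 | aryldiazoacetate carrying the complete tetrahydrofuran | COc1cc(C[C@@H]2O[C@H](c3cc(OC)c(OCc4ccc(OCc5ccccc5)c(OC)c4)c(c3)C(=[N+]=[N-])C(=O)OCC)[C@@H](COCc3ccccc3)[C@@H]2OCc2ccccc2)ccc1OCc1ccccc1
A6 | alternative 3 | cis-dihydrobenzofuran-3-carboxylate on the complete tetrahydrofuran | COc1cc(C[C@@H]2O[C@H](c3cc(OC)c4c(c3)[C@H](C(=O)OCC)[C@H](c3ccc(OCc5ccccc5)c(OC)c3)O4)[C@@H](COCc3ccccc3)[C@@H]2OCc2ccccc2)ccc1OCc1ccccc1
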